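**Strategy**

Everything rests on disconnecting the O1–C2 ether bond of the dihydropyran ring C. The feature exploited is that C2, the only stereocentre, is a secondary benzylic carbon on ring B (4-methoxyphenyl), while O1 is a phenolic oxygen of ring A tied to C2 through the four-atom chain C8a–C4a–C4–C3. An intramolecular Mitsunobu etherification therefore closes ring C in the 6-exo-tet mode and, by inversion, turns an (R)-carbinol into the (2S)-ether in one operation. The precursor is an open-chain (R)-1-(4-methoxyphenyl)-3-arylpropan-1-ol with a free ortho phenol, obtained by asymmetric transfer hydrogenation of a ketone assembled from 3,5-dimethoxy-4-prenylphenol, formaldehyde and 4'-methoxyacetophenone.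

Key step: step 7

Remark: the target is read as the (2S)-flavan; rings are lettered A (trioxygenated benzo ring), B (4-methoxyphenyl) and C (dihydropyran); compounds 1, 3, 7 and 10 are taken as commercial.

**Route**

Step 1
Reactants: 1 3,5-dimethoxyphenol
Product: 2 (3,5-dimethoxyphenoxy)tri(propan-2-yl)silane
Conditions: NaH, THF, 0 °C; TIPSCl, rt
Reagents that add atoms: triisopropylsilyl chloride, CC(C)[Si](Cl)(C(C)C)C(C)C
Why: O-silylation of the sodium phenoxide should mask the acidic OH as a bulky silyl ether that resists n-BuLi and does not direct metalation.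

Step 2
Reactants: 2 (3,5-dimethoxyphenoxy)tri(propan-2-yl)silane; 3 1-bromo-3-methylbut-2-ene (prenyl bromide)
Product: 6 3,5-dimethoxy-4-(3-methylbut-2-en-1-yl)phenol, via aryllithium 4 (not isolated), via prenylated silyl ether 5 (not isolated)
Conditions: n-BuLi, THF, 0 °C to rt; 3, −78 °C to rt; TBAF, rt
Reagents that add atoms: none
Why: Directed ortho-metalation should occur at the carbon flanked by both methoxy groups (the shielded silyloxy group does not compete), SN2 alkylation of aryllithium 4 with the primary allylic bromide installs the prenyl group, and fluoride desilylation in the same flask frees the phenol.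

Step 3
Reactants: 6 3,5-dimethoxy-4-(3-methylbut-2-en-1-yl)phenol; 7 formaldehyde (as paraformaldehyde)
Product: 9 6-hydroxy-2,4-dimethoxy-3-(3-methylbut-2-en-1-yl)benzaldehyde, via salicyl alcohol 8 (not isolated)
Conditions: MgCl2, Et3N, (CH2O)n, MeCN, reflux
Reagents that add atoms: none
Why: In this Casnati–Skattebøl ortho-formylation the magnesium phenoxide should deliver formaldehyde to the ortho carbon through a chelate to give salicyl alcohol 8, which a second formaldehyde oxidises by hydride transfer; the two ortho positions are equivalent and the first formyl group deactivates the ring against a second.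

Step 4
Reactants: 9 6-hydroxy-2,4-dimethoxy-3-(3-methylbut-2-en-1-yl)benzaldehyde; 10 1-(4-methoxyphenyl)ethan-1-one
Product: 12 (2E)-3-[6-hydroxy-2,4-dimethoxy-3-(3-methylbut-2-en-1-yl)phenyl]-1-(4-methoxyphenyl)prop-2-en-1-one, via aldol adduct 11 (not isolated)
Conditions: KOH, EtOH/H2O, rt to 40 °C; AcOH to pH 6
Reagents that add atoms: none
Why: Claisen–Schmidt condensation of the methyl ketone enolate with the non-enolisable aldehyde, followed by E1cB dehydration of aldol adduct 11, should give the conjugated (E)-enone, and the mild neutralisation avoids acid-induced closure to a flavylium salt.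

Step 5
Reactants: 12 (2E)-3-[6-hydroxy-2,4-dimethoxy-3-(3-methylbut-2-en-1-yl)phenyl]-1-(4-methoxyphenyl)prop-2-en-1-one
Product: 13 3-[6-hydroxy-2,4-dimethoxy-3-(3-methylbut-2-en-1-yl)phenyl]-1-(4-methoxyphenyl)propan-1-one
Conditions: H2 (1 atm), RhCl(PPh3)3 (5 mol%), toluene/EtOH, rt
Reagents that add atoms: none
Why: Homogeneous hydrogenation with RhCl(PPh3)3 discriminates alkenes by substitution, so the disubstituted enone C=C should be saturated while the trisubstituted prenyl alkene, the ketone and the arenes stay untouched (chemoselective alkene hydrogenation).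

Step 6
Reactants: 13 3-[6-hydroxy-2,4-dimethoxy-3-(3-methylbut-2-en-1-yl)phenyl]-1-(4-methoxyphenyl)propan-1-one
Product: 14 2-[(3R)-3-hydroxy-3-(4-methoxyphenyl)propyl]-3,5-dimethoxy-4-(3-methylbut-2-en-1-yl)phenol
Conditions: RuCl(p-cymene)[(R,R)-TsDPEN] (1 mol%), HCO2H/Et3N (5:2), EtOAc, 30 °C
Reagents that add atoms: none
Why: Noyori–Ikariya asymmetric transfer hydrogenation of the aryl alkyl ketone should deliver hydride through the CH/π-organised six-membered transition state, the (R,R)-ligand giving the (R)-carbinol as it does with acetophenone, and the polarity-driven ruthenium hydride leaves the prenyl alkene and the phenol alone.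

Step 7
Reactants: 14 2-[(3R)-3-hydroxy-3-(4-methoxyphenyl)propyl]-3,5-dimethoxy-4-(3-methylbut-2-en-1-yl)phenol
Product: 16 (2S)-5,7-dimethoxy-2-(4-methoxyphenyl)-6-(3-methylbut-2-en-1-yl)-3,4-dihydro-2H-chromene, via oxyphosphonium phenoxide 15 (not isolated)
Conditions: PPh3, DIAD, toluene, −20 to 0 °C
Reagents that add atoms: none
Why: PPh3 and DIAD form the betaine, which deprotonates the ring A phenol and converts the C2 carbinol into oxyphosphonium ion 15, whereupon the phenoxide O1 displaces triphenylphosphine oxide at C2 by intramolecular SN2 attack. The closest known reaction type is the intramolecular Mitsunobu etherification of 1-aryl-3-(2-hydroxyaryl)propan-1-ols to 2-arylchromans. Ring C is closed in the 6-exo-tet mode. The new C2 stereocentre is controlled by the substrate: backside attack inverts the (R)-carbinol set in step 6 and should give the (2S)-ether. The step needs SN2 closure to outrun ionisation of the 4-methoxybenzylic oxyphosphonium ion (racemisation or elimination to the styrene), and the high effective molarity of the phenoxide, the non-polar solvent and the low temperature are meant to secure this. The phenol is the only acidic pronucleophile, and the prenyl alkene and the methyl ethers are inert.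

**Compound list**

1 | 3,5-dimethoxyphenol | COc1cc(O)cc(OC)c1 | starting material
2 | (3,5-dimethoxyphenoxy)tri(propan-2-yl)silane | COc1cc(O[Si](C(C)C)(C(C)C)C(C)C)cc(OC)c1 | intermediate
3 | 1-bromo-3-methylbut-2-ene (prenyl bromide) | CC(C)=CCBr | starting material
4 | {2,6-dimethoxy-4-[tri(propan-2-yl)silyloxy]phenyl}lithium (aryllithium; not isolated) | [Li]c1c(OC)cc(O[Si](C(C)C)(C(C)C)C(C)C)cc1OC | intermediate
5 | [3,5-dimethoxy-4-(3-methylbut-2-en-1-yl)phenoxy]tri(propan-2-yl)silane (prenylated silyl ether; not isolated) | COc1cc(O[Si](C(C)C)(C(C)C)C(C)C)cc(OC)c1CC=C(C)C | intermediate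
6 | 3,5-dimethoxy-4-(3-methylbut-2-en-1-yl)phenol | COc1cc(O)cc(OC)c1CC=C(C)C | intermediate
7 | formaldehyde (used as paraformaldehyde) | C=O | starting material
8 | 2-(hydroxymethyl)-3,5-dimethoxy-4-(3-methylbut-2-en-1-yl)phenol (salicyl alcohol; in the flask as its magnesium phenoxide; not isolated) | OCc1c(O)cc(OC)c(CC=C(C)C)c1OC | intermediate
9 | 6-hydroxy-2,4-dimethoxy-3-(3-methylbut-2-en-1-yl)benzaldehyde | O=Cc1c(O)cc(OC)c(CC=C(C)C)c1OC | intermediate
10 | 1-(4-methoxyphenyl)ethan-1-one (4'-methoxyacetophenone) | COc1ccc(cc1)C(C)=O | starting material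
11 | 3-hydroxy-3-[6-hydroxy-2,4-dimethoxy-3-(3-methylbut-2-en-1-yl)phenyl]-1-(4-methoxyphenyl)propan-1-one (aldol adduct; racemic; not isolated) | COc1ccc(cc1)C(=O)CC(O)c1c(O)cc(OC)c(CC=C(C)C)c1OC | intermediate
12 | (2E)-3-[6-hydroxy-2,4-dimethoxy-3-(3-methylbut-2-en-1-yl)phenyl]-1-(4-methoxyphenyl)prop-2-en-1-one | COc1ccc(cc1)C(=O)/C=C/c1c(O)cc(OC)c(CC=C(C)C)c1OC | intermediate
13 | 3-[6-hydroxy-2,4-dimethoxy-3-(3-methylbut-2-en-1-yl)phenyl]-1-(4-methoxyphenyl)propan-1-one | COc1ccc(cc1)C(=O)CCc1c(O)cc(OC)c(CC=C(C)C)c1OC | intermediate
14 | 2-[(3R)-3-hydroxy-3-(4-methoxyphenyl)propyl]-3,5-dimethoxy-4-(3-methylbut-2-en-1-yl)phenol | COc1ccc(cc1)[C@H](O)CCc1c(O)cc(OC)c(CC=C(C)C)c1OC | intermediate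
15 | (R)-oxyphosphonium phenoxide zwitterion of 14 (not isolated) | COc1ccc(cc1)[C@H](O[P+](c1ccccc1)(c1ccccc1)c1ccccc1)CCc1c([O-])cc(OC)c(CC=C(C)C)c1OC | intermediate
16 | (2S)-5,7-dimethoxy-2-(4-methoxyphenyl)-6-(3-methylbut-2-en-1-yl)-3,4-dihydro-2H-chromene | COc1ccc([C@@H]2CCc3c(cc(OC)c(CC=C(C)C)c3OC)O2)cc1 | target

**Step count**

Total steps: 7. Longest linear sequence: 7 steps (1 to 16).

**Steps most likely to fail**

Step 7 (key step). The ring closure may leak into an ionisation pathway: the 4-methoxybenzylic oxyphosphonium ion can dissociate before the phenoxide attacks, which would erode the enantiomeric purity and divert material to the styrene by elimination. The fallback carries ring B as a 4-bromophenyl group, which does not stabilise a benzylic cation, and installs the methoxy group last by C–O coupling. It sets out from aldehyde 9 and returns to the route at target 16. Claisen–Schmidt condensation of 9 with 4'-bromoacetophenone (CC(=O)c1ccc(Br)cc1) under the conditions of step 4 should give bromo chalcone F1. Hydrogenation over RhCl(PPh3)3 as in step 5 should give bromo ketone F2, and transfer hydrogenation with RuCl(p-cymene)[(R,R)-TsDPEN] as in step 6 should give (R)-bromo carbinol F3. Mitsunobu closure as in step 7 should then give (2S)-bromo flavan F4, now by a clean SN2 path. Palladium-catalysed methoxylation of the aryl bromide (Pd2(dba)3, tBuBrettPhos, NaOtBu, MeOH, 1,4-dioxane, 50 °C) should deliver 16.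

Step 4. The condensation may stall: under KOH the aldehyde is present as its phenoxide, a poor electrophile flanked by two ortho substituents, so self-condensation of the ketone may compete with slow conversion, and careless acidification may close the product to a flavylium salt. The fallback replaces the base-mediated aldol condensation by a Wittig olefination under neutral conditions, in which the aldehyde stays protonated and hydrogen-bond activated. It sets out from aldehyde 9 and returns at chalcone 12. Compound 9 is heated in toluene at reflux with the purchased stabilised ylide (4-methoxyphenacylidene)triphenylphosphorane (COc1ccc(cc1)C(=O)C=P(c1ccccc1)(c1ccccc1)c1ccccc1), which should give the (E)-enone 12 directly.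

Step 5. Chemoselectivity may be lost: the enone alkene is shielded by the 2,6-disubstituted aryl group and deactivated by its donor substituents, so the forcing needed for full conversion may also saturate the prenyl alkene. The fallback builds the C3–C4 bond at the saturated oxidation level, so that no alkene has to be reduced beside the prenyl group. It sets out from aldehyde 9, bypasses steps 4 and 5, and returns at ketone 13. Reduction of 9 with NaBH4 in MeOH at 0 °C should give salicyl alcohol 8, which is used crude. Ketone 10 is condensed with morpholine (TiCl4, toluene) to give enamine F5. Heating 8 with F5 in toluene should expel water to form ortho-quinone methide F6, which is trapped in an inverse-demand hetero-Diels–Alder reaction as aminochroman F7. Hydrolysis of this N,O-ketal with dilute aqueous AcOH should release ketone 13.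

**Further compounds**

F1 | step 7 | (2E)-1-(4-bromophenyl)-3-[6-hydroxy-2,4-dimethoxy-3-(3-methylbut-2-en-1-yl)phenyl]prop-2-en-1-one | Brc1ccc(cc1)C(=O)/C=C/c1c(O)cc(OC)c(CC=C(C)C)c1OC
F2 | step 7 | 1-(4-bromophenyl)-3-[6-hydroxy-2,4-dimethoxy-3-(3-methylbut-2-en-1-yl)phenyl]propan-1-one | Brc1ccc(cc1)C(=O)CCc1c(O)cc(OC)c(CC=C(C)C)c1OC
F3 | step 7 | 2-[(3R)-3-(4-bromophenyl)-3-hydroxypropyl]-3,5-dimethoxy-4-(3-methylbut-2-en-1-yl)phenol | Brc1ccc(cc1)[C@H](O)CCc1c(O)cc(OC)c(CC=C(C)C)c1OC
F4 | step 7 | (2S)-2-(4-bromophenyl)-5,7-dimethoxy-6-(3-methylbut-2-en-1-yl)-3,4-dihydro-2H-chromene | Brc1ccc([C@@H]2CCc3c(cc(OC)c(CC=C(C)C)c3OC)O2)cc1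
F0 | step 4 | none | none
F5 | step 5 | 4-[1-(4-methoxyphenyl)ethenyl]morpholine | COc1ccc(cc1)C(=C)N1CCOCC1
F6 | step 5 | 3,5-dimethoxy-6-methylidene-4-(3-methylbut-2-en-1-yl)cyclohexa-2,4-dien-1-one | O=C1C=C(OC)C(CC=C(C)C)=C(OC)C1=C
F7 | step 5 | 4-[5,7-dimethoxy-2-(4-methoxyphenyl)-6-(3-methylbut-2-en-1-yl)-3,4-dihydro-2H-chromen-2-yl]morpholine (racemic) | COc1ccc(cc1)C1(CCc2c(O1)cc(OC)c(CC=C(C)C)c2OC)N1CCOCC1
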